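**Retrosynthetic overview** (carotenoid numbering: ring C1–C6, chain from C7)
1. C11=C12 by Wittig: C15 ring phosphonium salt (fragment 1) + C10 aldehyde ester (fragment 2). The methyl ester is carried in fragment 2, so nothing is oxidised once polyene and allylic diol are together.
2. Fragment 1: C9=C10 by HWE on a diol-enone; trans-5,6-diol by acid hydrolysis of an epoxy-enone (inversion at C5); enone by HWE on an epoxy aldehyde; oxirane by Sharpless asymmetric epoxidation of β-cyclogeraniol.
3. Fragment 2: two stabilised-ylide Wittig reactions on a C4 unit whose two ends are differentiated by lipase-catalysed mono-acetylation of (E)-but-2-ene-1,4-diol.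
4. Rings: the cyclohexane ring is bought intact (β-cyclocitral); the only ring formed is the oxirane (step 2), opened again in step 5.

Assumption: olefination reagents, oxidants, vinyl acetate and catalysts are treated as reagents and carry no compound number; the target SMILES is read as the trans-(5R,6R)-diol, all-E.

**Fragment 1**

Step 1
Reactants: 1 β-cyclocitral (2,6,6-trimethylcyclohex-1-ene-1-carbaldehyde)
Product: 2 β-cyclogeraniol [(2,6,6-trimethylcyclohex-1-en-1-yl)methanol]
Conditions: NaBH4, MeOH, 0 °C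
Reagents that add atoms: none
Why: Borohydride 1,2-reduction of a hindered enal; the tetrasubstituted β-carbon blocks conjugate reduction and no stereocentre is formed.

Step 2
Reactants: 2 β-cyclogeraniol
Product: 3 [(1S,6S)-2,2,6-trimethyl-7-oxabicyclo[4.1.0]heptan-1-yl]methanol
Conditions: Ti(OiPr)4 (20 mol%), L-(+)-diethyl tartrate (24 mol%), t-BuOOH (2 equiv, isooctane), 4 Å molecular sieves, CH2Cl2, −20 °C
Reagents that add atoms: tert-butyl hydroperoxide, CC(C)(C)OO
Why: Sharpless asymmetric epoxidation; the titanium–(R,R)-tartrate catalyst delivers oxygen to the same alkene face as in the geraniol to (2S,3S)-epoxygeraniol case, setting C5 and C6 together as the first stereocentres by asymmetric catalysis.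

Step 3
Reactants: 3 epoxy alcohol
Product: 4 (1R,6S)-2,2,6-trimethyl-7-oxabicyclo[4.1.0]heptane-1-carbaldehyde
Conditions: n-Pr4N[RuO4] (5 mol%), N-methylmorpholine N-oxide (1.5 equiv), 4 Å molecular sieves, CH2Cl2, rt
Reagents that add atoms: none
Why: Ley–Griffith oxidation under neutral conditions spares the acid-labile tetrasubstituted oxirane, and the aldehyde has no α-hydrogen so nothing can epimerise (descriptor changes by CIP priority only).

Step 4
Reactants: 4 epoxy aldehyde
Product: 5 (3E)-4-[(1R,6S)-2,2,6-trimethyl-7-oxabicyclo[4.1.0]heptan-1-yl]but-3-en-2-one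
Conditions: dimethyl (2-oxopropyl)phosphonate, NaH, THF, 0 °C → rt
Reagents that add atoms: dimethyl (2-oxopropyl)phosphonate, CC(=O)CP(=O)(OC)OC
Why: Horner–Wadsworth–Emmons olefination of a non-enolisable aldehyde gives the (E)-enone with the ring stereocentres untouched.

Step 5
Reactants: 5 epoxy-enone
Product: 6 (3E)-4-[(1R,2R)-1,2-dihydroxy-2,6,6-trimethylcyclohexyl]but-3-en-2-one
Conditions: HClO4 (0.2 M aq), THF, 0 °C → rt
Reagents that add atoms: water, O
Why: Acid-catalysed epoxide hydrolysis; the C6–O bond is deactivated by the electron-poor enone and shielded by the gem-dimethyl group, so the protonated oxirane opens at C5 with water entering anti (inversion at C5, retention at C6) to give the trans-(1R,2R)-diol.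

Step 6
Reactants: 6 diol-enone
Product: 7 ethyl (2E,4E)-5-[(1R,2R)-1,2-dihydroxy-2,6,6-trimethylcyclohexyl]-3-methylpenta-2,4-dienoate
Conditions: triethyl phosphonoacetate (4.5 equiv), NaH (4.5 equiv), THF, 0 °C → rt; minor 2Z isomer removed on SiO2
Reagents that add atoms: triethyl phosphonoacetate, CCOC(=O)CP(=O)(OCC)OCC
Why: Horner–Wadsworth–Emmons olefination of the methyl ketone is E-selective (about 6–9:1 expected, isomers separable); excess reagent covers the two tertiary hydroxyls, which as alkoxides have no fragmentation pathway.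

Step 7
Reactants: 7 dienoate
Product: 8 (2E,4E)-5-[(1R,2R)-1,2-dihydroxy-2,6,6-trimethylcyclohexyl]-3-methylpenta-2,4-dien-1-ol
Conditions: i-Bu2AlH (5 equiv), CH2Cl2, −78 → −20 °C; aq. KNaC4H4O6 work-up
Reagents that add atoms: none
Why: Hydride 1,2-reduction of the conjugated ester to the allylic alcohol without touching the diene or the stereocentres.

Step 8
Reactants: 8 triol
Product: 9 [(2E,4E)-5-[(1R,2R)-1,2-dihydroxy-2,6,6-trimethylcyclohexyl]-3-methylpenta-2,4-dien-1-yl]triphenylphosphonium bromide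
Conditions: Ph3P·HBr (1.05 equiv), MeOH, 0 °C → rt
Reagents that add atoms: triphenylphosphine hydrobromide, [Br-].[PH+](c1ccccc1)(c1ccccc1)c1ccccc1
Why: Phosphonium salt formation by ionisation of the primary dienylic alcohol under the weak acid and capture of the pentadienyl cation by PPh3 at the terminal carbon; the tertiary carbinols, each inductively deactivated by its neighbour, are expected to survive.

**Fragment 2**

Step 9
Reactants: 10 (E)-but-2-ene-1,4-diol
Product: 11 (E)-4-hydroxybut-2-en-1-yl acetate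
Conditions: immobilised Candida antarctica lipase B (a lipase), vinyl acetate (1.1 equiv), THF, 25 °C, stopped at maximum monoester
Reagents that add atoms: vinyl acetate, CC(=O)OC=C
Why: Lipase-catalysed irreversible transesterification; the enzyme acylates the polar diol much faster than the monoacetate, so the symmetric C4 unit is desymmetrised well beyond the statistical limit, which is the step that differentiates the future ester end from the future aldehyde end.

Step 10
Reactants: 11 monoacetate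
Product: 12 (E)-4-oxobut-2-en-1-yl acetate
Conditions: MnO2 (15 equiv), CH2Cl2, rt
Reagents that add atoms: none
Why: Selective heterogeneous oxidation of the allylic alcohol to the enal with retention of the E geometry.

Step 11
Reactants: 12 acetoxy enal
Product: 13 methyl (2E,4E)-6-acetoxy-2-methylhexa-2,4-dienoate
Conditions: methyl 2-(triphenylphosphoranylidene)propanoate (1.1 equiv), CH2Cl2, rt
Reagents that add atoms: methyl 2-(triphenylphosphoranylidene)propanoate, COC(=O)C(C)=P(c1ccccc1)(c1ccccc1)c1ccccc1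
Why: Wittig olefination with a stabilised α-methyl ylide gives the (2E)-trisubstituted enoate; the 4E bond comes unchanged from 10.

Step 12
Reactants: 13 acetoxy dienoate
Product: 14 methyl (2E,4E)-6-hydroxy-2-methylhexa-2,4-dienoate
Conditions: K2CO3 (0.2 equiv), MeOH, 0 °C
Reagents that add atoms: none
Why: Base-catalysed methanolysis (transesterification) removes the allylic acetate, while exchange at the methyl ester is degenerate.

Step 13
Reactants: 14 hydroxy dienoate
Product: 15 methyl (2E,4E)-2-methyl-6-oxohexa-2,4-dienoate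
Conditions: MnO2 (15 equiv), CH2Cl2, rt
Reagents that add atoms: none
Why: Allylic alcohol oxidation to the dienal with no change in alkene geometry.

Step 14
Reactants: 15 dienal ester
Product: 16 methyl (2E,4E,6E)-2,7-dimethyl-8-oxoocta-2,4,6-trienoate
Conditions: 2-(triphenylphosphoranylidene)propanal (1.1 equiv), toluene, 70 °C
Reagents that add atoms: 2-(triphenylphosphoranylidene)propanal, CC(C=O)=P(c1ccccc1)(c1ccccc1)c1ccccc1
Why: Wittig olefination with the formyl-stabilised ylide is E-selective and stops after one homologation because the α-methyl enal product is less electrophilic than 15.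

**Coupling**

Step 15
Reactants: 9 C15 phosphonium bromide + 16 C10 aldehyde ester
Product: 19 methyl (2E,4E,6E,8E,10E,12E)-13-[(1R,2R)-1,2-dihydroxy-2,6,6-trimethylcyclohexyl]-2,7,11-trimethyltrideca-2,4,6,8,10,12-hexaenoate, via C15 phosphorus ylide 17 (not isolated), via 8Z isomer 18 (not isolated)
Conditions: NaOMe (1.2 equiv), CH2Cl2/MeOH, 0 °C → rt; then EtOAc, reflux, N2, dark
Reagents that add atoms: none
Why: Wittig olefination of the allylic ylide with the enal builds C11=C12; the E/Z mixture converges on the all-E hexaene on heating because the cis isomer at that bond is sterically strained, and the ring stereocentres are not involved.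

**Compound list**
1 | β-cyclocitral (2,6,6-trimethylcyclohex-1-ene-1-carbaldehyde) | CC1=C(C=O)C(C)(C)CCC1 | starting material
2 | β-cyclogeraniol, (2,6,6-trimethylcyclohex-1-en-1-yl)methanol | CC1=C(CO)C(C)(C)CCC1 | intermediate
3 | [(1S,6S)-2,2,6-trimethyl-7-oxabicyclo[4.1.0]heptan-1-yl]methanol | OC[C@@]1(O2)C(C)(C)CCC[C@@]12C | intermediate
4 | (1R,6S)-2,2,6-trimethyl-7-oxabicyclo[4.1.0]heptane-1-carbaldehyde | O=C[C@@]1(O2)C(C)(C)CCC[C@@]12C | intermediate
5 | (3E)-4-[(1R,6S)-2,2,6-trimethyl-7-oxabicyclo[4.1.0]heptan-1-yl]but-3-en-2-one | CC(=O)/C=C/[C@@]1(O2)C(C)(C)CCC[C@@]12C | intermediate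
6 | (3E)-4-[(1R,2R)-1,2-dihydroxy-2,6,6-trimethylcyclohexyl]but-3-en-2-one | CC(=O)/C=C/[C@@]1(O)C(C)(C)CCC[C@@]1(C)O | intermediate
7 | ethyl (2E,4E)-5-[(1R,2R)-1,2-dihydroxy-2,6,6-trimethylcyclohexyl]-3-methylpenta-2,4-dienoate | CCOC(=O)/C=C(C)/C=C/[C@@]1(O)C(C)(C)CCC[C@@]1(C)O | intermediate
8 | (2E,4E)-5-[(1R,2R)-1,2-dihydroxy-2,6,6-trimethylcyclohexyl]-3-methylpenta-2,4-dien-1-ol | OC/C=C(C)/C=C/[C@@]1(O)C(C)(C)CCC[C@@]1(C)O | intermediate
9 | [(2E,4E)-5-[(1R,2R)-1,2-dihydroxy-2,6,6-trimethylcyclohexyl]-3-methylpenta-2,4-dien-1-yl]triphenylphosphonium bromide | [Br-].c1ccccc1[P+](c1ccccc1)(c1ccccc1)C/C=C(C)/C=C/[C@@]1(O)C(C)(C)CCC[C@@]1(C)O | intermediate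
10 | (E)-but-2-ene-1,4-diol | OC/C=C/CO | starting material
11 | (E)-4-hydroxybut-2-en-1-yl acetate | CC(=O)OC/C=C/CO | intermediate
12 | (E)-4-oxobut-2-en-1-yl acetate | CC(=O)OC/C=C/C=O | intermediate
13 | methyl (2E,4E)-6-acetoxy-2-methylhexa-2,4-dienoate | COC(=O)/C(C)=C/C=C/COC(C)=O | intermediate
14 | methyl (2E,4E)-6-hydroxy-2-methylhexa-2,4-dienoate | COC(=O)/C(C)=C/C=C/CO | intermediate
15 | methyl (2E,4E)-2-methyl-6-oxohexa-2,4-dienoate | COC(=O)/C(C)=C/C=C/C=O | intermediate
16 | methyl (2E,4E,6E)-2,7-dimethyl-8-oxoocta-2,4,6-trienoate | COC(=O)/C(C)=C/C=C/C=C(C)/C=O | intermediate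
17 | (1R,2R)-1-[(1E,3E)-3-methyl-5-(triphenylphosphoranylidene)penta-1,3-dien-1-yl]-2,6,6-trimethylcyclohexane-1,2-diol (C15 phosphorus ylide) | c1ccccc1P(c1ccccc1)(c1ccccc1)=C/C=C(C)/C=C/[C@@]1(O)C(C)(C)CCC[C@@]1(C)O | intermediate
18 | methyl (2E,4E,6E,8Z,10E,12E)-13-[(1R,2R)-1,2-dihydroxy-2,6,6-trimethylcyclohexyl]-2,7,11-trimethyltrideca-2,4,6,8,10,12-hexaenoate (8Z isomer) | COC(=O)/C(C)=C/C=C/C=C(C)/C=C\C=C(C)\C=C\[C@@]1(O)C(C)(C)CCC[C@@]1(C)O | intermediate
19 | methyl (2E,4E,6E,8E,10E,12E)-13-[(1R,2R)-1,2-dihydroxy-2,6,6-trimethylcyclohexyl]-2,7,11-trimethyltrideca-2,4,6,8,10,12-hexaenoate | COC(=O)/C(C)=C/C=C/C=C(C)/C=C/C=C(C)/C=C/[C@@]1(O)C(C)(C)CCC[C@@]1(C)O | target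

**Step count**
Total: 15 steps. Longest linear sequence: 9 steps (steps 1–8, then 15). The fragment 2 arm is 6 steps (9–14) before the coupling.

**Three steps most likely to fail**

Risk at step 5 (epoxide hydrolysis: proton loss from the C5 cation to allylic alcohols, partial syn opening, enone-derived by-products). The fallback sets out from 3 and comes back at 6. The oxirane is hydrolysed at the alcohol stage (0.1 M HClO4, THF/H2O, 0 °C), where the hydroxymethyl group likewise disfavours C6–O cleavage, giving (1S,2R)-1-(hydroxymethyl)-2,6,6-trimethylcyclohexane-1,2-diol F1. Only the primary carbinol is then oxidised (SO3·pyridine, DMSO, i-Pr2NEt, 0 °C; no glycol-cleaving oxidant) to (1R,2R)-1,2-dihydroxy-2,6,6-trimethylcyclohexane-1-carbaldehyde F2. A neutral Wittig reaction with 1-(triphenylphosphoranylidene)propan-2-one in toluene at 60 °C, chosen to avoid base-induced α-ketol rearrangement, gives 6.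

Risk at step 8 (the acidic salt formation may ionise the tertiary allylic C6 carbinol). The fallback sets out from 8 and comes back at 19. Neutral Appel bromination (CBr4, PPh3, CH2Cl2, −20 °C) of the primary alcohol gives (1R,2R)-1-[(1E,3E)-5-bromo-3-methylpenta-1,3-dien-1-yl]-2,6,6-trimethylcyclohexane-1,2-diol F3. A Michaelis–Becker reaction with NaP(O)(OEt)2 (THF, 0 °C) gives diethyl [(2E,4E)-5-[(1R,2R)-1,2-dihydroxy-2,6,6-trimethylcyclohexyl]-3-methylpenta-2,4-dien-1-yl]phosphonate F4. An E-selective Horner–Wadsworth–Emmons reaction of F4 with 16 (NaN(SiMe3)2, 3.2 equiv, THF, −78 → 0 °C) gives 19 directly.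

Risk at step 15 (poor E/Z ratio or incomplete thermal equilibration, ylide decomposition next to the free diol). The fallback sets out from 8 and comes back at 19. A Mitsunobu thioetherification with 1,3-benzothiazole-2-thiol (PPh3, diisopropyl azodicarboxylate, THF, 0 °C) gives (1R,2R)-1-[(1E,3E)-5-(1,3-benzothiazol-2-ylsulfanyl)-3-methylpenta-1,3-dien-1-yl]-2,6,6-trimethylcyclohexane-1,2-diol F5. Oxidation with H2O2 and (NH4)6Mo7O24·4H2O in EtOH at 0 °C gives (1R,2R)-1-[(1E,3E)-5-(1,3-benzothiazol-2-ylsulfonyl)-3-methylpenta-1,3-dien-1-yl]-2,6,6-trimethylcyclohexane-1,2-diol F6. A Julia–Kocienski olefination of F6 with 16 (NaN(SiMe3)2, THF, −78 °C → rt) gives 19.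

Further compounds
F1 | step 5 | (1S,2R)-1-(hydroxymethyl)-2,6,6-trimethylcyclohexane-1,2-diol | OC[C@@]1(O)C(C)(C)CCC[C@@]1(C)O
F2 | step 5 | (1R,2R)-1,2-dihydroxy-2,6,6-trimethylcyclohexane-1-carbaldehyde | O=C[C@@]1(O)C(C)(C)CCC[C@@]1(C)O
F3 | step 8 | (1R,2R)-1-[(1E,3E)-5-bromo-3-methylpenta-1,3-dien-1-yl]-2,6,6-trimethylcyclohexane-1,2-diol | BrC/C=C(C)/C=C/[C@@]1(O)C(C)(C)CCC[C@@]1(C)O
F4 | step 8 | diethyl [(2E,4E)-5-[(1R,2R)-1,2-dihydroxy-2,6,6-trimethylcyclohexyl]-3-methylpenta-2,4-dien-1-yl]phosphonate | CCOP(=O)(OCC)C/C=C(C)/C=C/[C@@]1(O)C(C)(C)CCC[C@@]1(C)O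
F5 | step 15 | (1R,2R)-1-[(1E,3E)-5-(1,3-benzothiazol-2-ylsulfanyl)-3-methylpenta-1,3-dien-1-yl]-2,6,6-trimethylcyclohexane-1,2-diol | c1ccc2sc(SC/C=C(C)/C=C/[C@@]3(O)C(C)(C)CCC[C@@]3(C)O)nc2c1
F6 | step 15 | (1R,2R)-1-[(1E,3E)-5-(1,3-benzothiazol-2-ylsulfonyl)-3-methylpenta-1,3-dien-1-yl]-2,6,6-trimethylcyclohexane-1,2-diol | c1ccc2sc(S(=O)(=O)C/C=C(C)/C=C/[C@@]3(O)C(C)(C)CCC[C@@]3(C)O)nc2c1
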